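One percentage point of product in these readings counts on the two substrates together, so it costs two points of its own substrate's charge.

| flask | left-handed substrate | right-handed substrate | coupling partner | free catalyst | remark | time |
|---|---|---|---|---|---|---|
| gamma | 0.80 M | 0.80 M | 0.80 M | 10 mM | run made earlier |  |
| zeta | 0.80 M | 0.80 M | 0.80 M | 40 mM | run made earlier |  |
| north-east | 0.80 M | 0.80 M | 0.800 M | 20 mM |  | 80 min |
| north-west | 0.80 M | 0.80 M | 0.800 M | 20 mM |  | 25 min |

| run | time / min | left-handed product / % | right-handed product / % |
|---|---|---|---|
| gamma | 8.00 | 6.2 | 1.5 |
| gamma | 12.0 | 9.5 | 2.3 |
| gamma | 20.0 | 11.2 | 2.6 |
| gamma | 40.0 | 11.4 | 3.4 |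
| gamma | 60.0 | 9.5 | 3.9 |
| gamma | 90.0 | 10.7 | 3.4 |
| zeta | 8.00 | 17.8 | 6.5 |
| zeta | 12.0 | 17.8 | 8.4 |
| zeta | 20.0 | 22.4 | 8.3 |
| zeta | 40.0 | 20.5 | 6.8 |
| zeta | 60.0 | 21.5 | 8.4 |
| zeta | 90.0 | 20.9 | 8.1 |

(readings scatter by 1 percentage point)

- free catalyst is single-handed; left-handed substrate and right-handed substrate are mirror images of each other, charged as a racemate, each of them at the stated concentration
- an excess is below zero if the other one leads

1. which of the two ends with the higher excess of left-handed product over right-handed product in the product ("neither" if they lie within 2 percentage points) (north-east / north-west / neither)
2. excess of left-handed product over right-handed product in the product at the end, north-east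
3. excess of left-handed product over right-handed product in the product at the end, north-west

Two chemists disagree about these flasks. The first watches the clock. From 20.0 min on, the excess averages 52.6% in the gamma run and 45.9% in the zeta run, lower where the readings show more product. So she expects north-east, given 3.20 times the time of north-west, to react further and end lower.

The second watches the catalyst. The zeta run holds 21.3% left-handed and 7.90% right-handed product over those readings, with no climb. Yet by the product count in that run the coupling partner, the limiting reagent, still has 0.415 of its charge, and the left-handed substrate 0.574, the right-handed 0.842.

Both accept one rule. If each substrate goes at a rate proportional to its own amount, multiplied by the same catalyst and partner terms for both, the logarithm of the left-handed fraction left divided by that of the right-handed stays constant, however the catalyst fares. This ratio, the selectivity factor, reads 3.23 in the zeta run, a reading with its scatter. It ties the excess to the fractions left, so the clock counts while those fractions move.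

The second's number is the forecast: 49% for north-east, 49% for north-west, answer neither, since “the catalyst is evidently dying”.

North-east ends at 46.2% and north-west at 46.3%, so the answer is neither.

    free catalyst → spent catalyst B (k = 0.120 /min)
    coupling partner + free catalyst + right-handed substrate → free catalyst + right-handed product (k = 1.50 /M²/min)
    coupling partner + free catalyst + left-handed substrate → free catalyst + left-handed product (k = 4.60 /M²/min)
    2 free catalyst → spent catalyst A (k = 0.900 /M/min)
    2 coupling partner → homo dimer (k = 0.00750 /M/min)

The clock's region is the opening minutes: north-east had reacted 16.3% of the two substrates by 8.00 min, against 21.4% at 80 min. In north-east, 69% of the left-handed substrate is left, and the selectivity factor of 3.23 gives 89.1% of the right-handed, where the flask holds 88%. A neighbour of north-west with 2.0 M of coupling partner keeps 41% of the left-handed substrate, so the factor gives 76.1% of the right-handed and an excess of 42.3%, and that flask shows 75% and 40.2%.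

The runs were computed with made-up constants; the scatter is artificial.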